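**Retrosynthetic overview**

1. The target is a 14-membered carbocycle (C1–C14) bridged by a seven-membered α-methylene lactone (C1, C15, C16, O, C12, C13, C14). The strategy rests on the Z-trisubstituted C7=C8 alkene of the large ring, which lies between the C6 carbinol and the primary carbon C9.
2. Key disconnection C8–C9 (sp2–sp3): a Z-alkenyl iodide at C8 and a C9 borane made from the vinyl group on C11 are joined by a B-alkyl Suzuki macrocyclisation.
3. The seco compound is cut at C2–C3: Negishi coupling of a lactone CH2ZnBr (C2) with a Z-iodoalkene (C3–C7, C6 from a glycidyl ether), then hydroxyl-directed epoxidation (C3, C4) and iodo-olefination of a C7 aldehyde.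
4. The lactone fragment comes from Baeyer–Villiger oxidation of a cyclohexanone; C1 is set by rhodium-catalysed conjugate addition, C12 and C11 by an acrolein aldol.
5. Ring order: six-membered carbocycle, then seven-membered lactone (step 7), then epoxide (step 11), then 14-membered ring (step 16); methylenation and desilylation come last.

Key step: step 16

Remark: numbering is C1 = lactone-ring CH, C2–C14 round the carbocycle, C15/C16/C17 = lactone α-carbon, carbonyl and exocyclic CH2, C18–C20 = methyls on C4, C8, C12. Hydride trans-hydroalumination of an alkynol would reduce the lactone, so the Z-iodoalkene is made by olefination of a C7 aldehyde. Racemic 1 is used because its stereocentre is erased in step 2. TBS = tert-butyldimethylsilyl, PMB = 4-methoxybenzyl.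

**Route**

Step 1
Reactants: 1 6-methylcyclohex-2-en-1-one (racemic); 2 (E)-prop-1-enylboronic acid
Product: 3 (5R)-2-methyl-5-[(E)-prop-1-enyl]cyclohexan-1-one (epimers at C2)
Conditions: Rh(acac)(C2H4)2 (3 mol %), (R)-BINAP, dioxane–H2O 10:1, 100 °C
Reagents that add atoms: none
Why: Hayashi–Miyaura asymmetric 1,4-addition of an alkenylboronic acid, in which the (R)-BINAP–rhodium alkenyl species (the ligand enantiomer that gives 5R) adds to one enantioface of the enone and sets C1, whatever the configuration of the methyl-bearing carbon that is erased in step 2.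

Step 2
Reactants: 3 (5R)-2-methyl-5-[(E)-prop-1-enyl]cyclohexan-1-one
Product: 4 trimethyl{[(5R)-2-methyl-5-[(E)-prop-1-enyl]cyclohex-1-en-1-yl]oxy}silane
Conditions: Me3SiCl, NaI, Et3N, MeCN, rt
Reagents that add atoms: chlorotrimethylsilane C[Si](C)(C)Cl
Why: Equilibrating silylation (Me3SiI formed in the flask) should give mainly the thermodynamic, tetrasubstituted silyl enol ether towards the methyl-bearing carbon, which fixes the site of the next C–C bond; the minor regioisomer is removed after the aldol.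

Step 3
Reactants: 4 trimethyl{[(5R)-2-methyl-5-[(E)-prop-1-enyl]cyclohex-1-en-1-yl]oxy}silane; 5 acrolein
Product: 8 (2R,5R)-2-[(1R)-1-hydroxyprop-2-enyl]-2-methyl-5-[(E)-prop-1-enyl]cyclohexan-1-one, via lithium enolate 6 (not isolated), via dicyclohexylboron enolate 7 (not isolated)
Conditions: MeLi, THF, 0 °C; (c-C6H11)2BCl, −78 °C; 5, −78 to −40 °C; then H2O2, pH 7 buffer, MeOH, 0 °C
Reagents that add atoms: none
Why: Regiospecific enolate formation by MeLi cleavage of the silyl enol ether, transmetalation to boron and a Zimmerman–Traxler aldol: acrolein should add axially to the half-chair enolate on the face cis to the equatorial C1 substituent (sets C12), and its vinyl group sits equatorial in the chair transition state of the ring-locked E-enolate (sets C11, methyl and hydroxyl syn).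

Step 4
Reactants: 8 (2R,5R)-2-[(1R)-1-hydroxyprop-2-enyl]-2-methyl-5-[(E)-prop-1-enyl]cyclohexan-1-one
Product: 9 (2R,5R)-2-methyl-5-[(E)-prop-1-enyl]-2-[(1R)-1-(TBS-oxy)prop-2-enyl]cyclohexan-1-one
Conditions: TBSOTf, 2,6-lutidine, CH2Cl2, −78 to 0 °C
Reagents that add atoms: tert-butyldimethylsilyl triflate CC(C)(C)[Si](C)(C)OS(=O)(=O)C(F)(F)F
Why: Silylation with the silyl triflate caps the hindered secondary alcohol next to the quaternary carbon, which blocks retro-aldol and protects C11–OH until the last step.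

Step 5
Reactants: 9 (2R,5R)-2-methyl-5-[(E)-prop-1-enyl]-2-[(1R)-1-(TBS-oxy)prop-2-enyl]cyclohexan-1-one
Product: 11 (2R,5R)-5-(hydroxymethyl)-2-methyl-2-[(1R)-1-(TBS-oxy)prop-2-enyl]cyclohexan-1-one, via keto aldehyde 10 (not isolated)
Conditions: O3, CH2Cl2–MeOH, −78 °C (Sudan Red 7B end point); Me2S, −78 °C to rt; then NaBH4, −78 °C
Reagents that add atoms: ozone [O-][O+]=O
Why: Ozonolysis should cleave the unhindered 1,2-disubstituted propenyl group before the vinyl group, which is deactivated by the allylic silyloxy group and shielded by the quaternary carbon, and NaBH4 at −78 °C reduces the aldehyde but not the hindered ketone.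

Step 6
Reactants: 11 (2R,5R)-5-(hydroxymethyl)-2-methyl-2-[(1R)-1-(TBS-oxy)prop-2-enyl]cyclohexan-1-one
Product: 12 (2R,5R)-5-(bromomethyl)-2-methyl-2-[(1R)-1-(TBS-oxy)prop-2-enyl]cyclohexan-1-one
Conditions: CBr4, PPh3, CH2Cl2, 0 °C
Reagents that add atoms: carbon tetrabromide BrC(Br)(Br)Br
Why: The Appel reaction turns the primary alcohol into a bromide, which survives the peracid of step 7 (an iodide would not) and cannot translactonise onto the later lactone carbonyl (a free γ-hydroxyl would).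

Step 7
Reactants: 12 (2R,5R)-5-(bromomethyl)-2-methyl-2-[(1R)-1-(TBS-oxy)prop-2-enyl]cyclohexan-1-one
Product: 13 (4R,7R)-4-(bromomethyl)-7-methyl-7-[(1R)-1-(TBS-oxy)prop-2-enyl]oxepan-2-one
Conditions: mCPBA, NaHCO3, CH2Cl2, rt
Reagents that add atoms: 3-chloroperbenzoic acid OOC(=O)c1cccc(Cl)c1
Why: In the Baeyer–Villiger oxidation the quaternary carbon C12 migrates in preference to the CH2 group and with retention, giving the seven-membered lactone, while the electron-poor, hindered vinyl group should be epoxidised far more slowly.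

Step 8
Reactants: 14 (R)-2-[(4-methoxybenzyloxy)methyl]oxirane
Product: 15 (2R)-1-(4-methoxybenzyloxy)pent-4-yn-2-ol
Conditions: LiC≡CH·H2NCH2CH2NH2, DMSO, rt
Reagents that add atoms: lithium acetylide–ethylenediamine complex [Li+].[C-]#C.NCCN
Why: SN2 opening of the terminal epoxide at its CH2 carbon by the acetylide leaves the chiral-pool stereocentre (the later C6) untouched.

Step 9
Reactants: 15 (2R)-1-(4-methoxybenzyloxy)pent-4-yn-2-ol
Product: 17 (2R,4Z)-5-iodo-1-(4-methoxybenzyloxy)-4-methylpent-4-en-2-ol, via Z-alkenylalane 16 (not isolated)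
Conditions: Me3Al, Cp2ZrCl2 (25 mol %), ClCH2CH2Cl, rt then 60 °C; I2, THF, −30 °C
Reagents that add atoms: trimethylaluminium C[Al](C)C; iodine II
Why: Zirconium-catalysed carboalumination of a homopropargylic alcohol (Negishi carboalumination), followed by alkoxide-chelation-driven isomerisation of the alkenylalane and iodinolysis with retention, should give the Z-iodoalkene that carries the C18 methyl and fixes the later cis-epoxide geometry.

Step 10
Reactants: 13 (4R,7R)-4-(bromomethyl)-7-methyl-7-[(1R)-1-(TBS-oxy)prop-2-enyl]oxepan-2-one; 17 (2R,4Z)-5-iodo-1-(4-methoxybenzyloxy)-4-methylpent-4-en-2-ol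
Product: 19 (4S,7R)-4-[(2Z,5R)-5-hydroxy-6-(PMB-oxy)-3-methylhex-2-enyl]-7-methyl-7-[(1R)-1-(TBS-oxy)prop-2-enyl]oxepan-2-one, via alkylzinc bromide 18 (not isolated)
Conditions: 13, Zn dust, LiCl, THF, 50 °C; then 17, Pd(OAc)2 (5 mol %), SPhos, THF, rt
Reagents that add atoms: none
Why: LiCl-promoted zinc insertion gives a lactone-tolerant primary alkylzinc bromide, and the Negishi sp3–sp2 coupling with the alkenyl iodide forms C2–C3 with retention of the Z geometry while the weakly basic organozinc tolerates the free hydroxyl.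

Step 11
Reactants: 19 (4S,7R)-4-[(2Z,5R)-5-hydroxy-6-(PMB-oxy)-3-methylhex-2-enyl]-7-methyl-7-[(1R)-1-(TBS-oxy)prop-2-enyl]oxepan-2-one
Product: 20 (4S,7R)-4-{[(2R,3S)-3-[(2R)-2-hydroxy-3-(PMB-oxy)propyl]-3-methyloxiran-2-yl]methyl}-7-methyl-7-[(1R)-1-(TBS-oxy)prop-2-enyl]oxepan-2-one
Conditions: VO(acac)2 (5 mol %), t-BuOOH, CH2Cl2, 0 °C to rt
Reagents that add atoms: tert-butyl hydroperoxide CC(C)(C)OO
Why: Hydroxyl-directed vanadium-catalysed epoxidation of a homoallylic alcohol, in whose chair vanadate transition state the C6 substituent is equatorial and allylic strain from the Z substituent fixes the alkene face, should give the 1,3-syn epoxy alcohol (3R,4S) and leave the undirected vinyl group alone.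

Step 12
Reactants: 20 (4S,7R)-4-{[(2R,3S)-3-[(2R)-2-hydroxy-3-(PMB-oxy)propyl]-3-methyloxiran-2-yl]methyl}-7-methyl-7-[(1R)-1-(TBS-oxy)prop-2-enyl]oxepan-2-one
Product: 21 (4S,7R)-4-{[(2R,3S)-3-[(2R)-3-(PMB-oxy)-2-(TBS-oxy)propyl]-3-methyloxiran-2-yl]methyl}-7-methyl-7-[(1R)-1-(TBS-oxy)prop-2-enyl]oxepan-2-one
Conditions: TBSCl, imidazole, DMF, rt
Reagents that add atoms: tert-butyldimethylsilyl chloride CC(C)(C)[Si](C)(C)Cl
Why: Silylation of the unhindered secondary alcohol under non-acidic conditions keeps the epoxide intact and removes the hydroxyl that could open it.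

Step 13
Reactants: 21 (4S,7R)-4-{[(2R,3S)-3-[(2R)-3-(PMB-oxy)-2-(TBS-oxy)propyl]-3-methyloxiran-2-yl]methyl}-7-methyl-7-[(1R)-1-(TBS-oxy)prop-2-enyl]oxepan-2-one
Product: 22 (4S,7R)-4-{[(2R,3S)-3-[(2R)-3-hydroxy-2-(TBS-oxy)propyl]-3-methyloxiran-2-yl]methyl}-7-methyl-7-[(1R)-1-(TBS-oxy)prop-2-enyl]oxepan-2-one
Conditions: DDQ, CH2Cl2–pH 7 buffer, 0 °C
Reagents that add atoms: none
Why: Oxidative cleavage of the 4-methoxybenzyl ether by DDQ in buffered medium frees the primary alcohol without touching the silyl ethers, the epoxide, the lactone or the alkene; the epoxy alcohol is kept cold and neutral and oxidised at once.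

Step 14
Reactants: 22 (4S,7R)-4-{[(2R,3S)-3-[(2R)-3-hydroxy-2-(TBS-oxy)propyl]-3-methyloxiran-2-yl]methyl}-7-methyl-7-[(1R)-1-(TBS-oxy)prop-2-enyl]oxepan-2-one
Product: 23 (4S,7R)-4-{[(2R,3S)-3-methyl-3-[(2R)-3-oxo-2-(TBS-oxy)propyl]oxiran-2-yl]methyl}-7-methyl-7-[(1R)-1-(TBS-oxy)prop-2-enyl]oxepan-2-one
Conditions: Dess–Martin periodinane, NaHCO3, CH2Cl2, 0 °C
Reagents that add atoms: none
Why: Dess–Martin oxidation under buffered conditions gives the α-silyloxy aldehyde without epimerisation at C6.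

Step 15
Reactants: 23 (4S,7R)-4-{[(2R,3S)-3-methyl-3-[(2R)-3-oxo-2-(TBS-oxy)propyl]oxiran-2-yl]methyl}-7-methyl-7-[(1R)-1-(TBS-oxy)prop-2-enyl]oxepan-2-one
Product: 24 (4S,7R)-4-{[(2R,3S)-3-[(2R,3Z)-4-iodo-2-(TBS-oxy)pent-3-enyl]-3-methyloxiran-2-yl]methyl}-7-methyl-7-[(1R)-1-(TBS-oxy)prop-2-enyl]oxepan-2-one
Conditions: [Ph3PCH(I)CH3]I, NaN(SiMe3)2, THF, −78 °C; then 23, −78 to −20 °C
Reagents that add atoms: (1-iodoethyl)triphenylphosphonium iodide CC(I)[P+](c1ccccc1)(c1ccccc1)c1ccccc1.[I-]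
Why: Stork–Zhao-type olefination with the α-iodoethylidene ylide should give the Z-2-iodoalkene (iodine cis to C6) through the kinetically favoured cis-oxaphosphetane, at a temperature where lactone and epoxide are inert.

Step 16
Reactants: 24 (4S,7R)-4-{[(2R,3S)-3-[(2R,3Z)-4-iodo-2-(TBS-oxy)pent-3-enyl]-3-methyloxiran-2-yl]methyl}-7-methyl-7-[(1R)-1-(TBS-oxy)prop-2-enyl]oxepan-2-one
Product: 26 bis-TBS macrocyclic lactone without the exocyclic methylene (1S,3R,4S,6R,7Z,11R,12R), via B-alkyl-9-BBN borane 25 (not isolated)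
Conditions: 9-BBN, THF, rt; then Pd(dppf)Cl2 (20 mol %), AsPh3, Cs2CO3, DMF–THF–H2O, slow addition (final 2 mM), rt
Reagents that add atoms: none
Why: 9-BBN adds anti-Markovnikov to the only monosubstituted alkene (C9=C10) and places boron on C9, while the trisubstituted iodoalkene, the epoxide and the lactone are not touched at room temperature. Zerovalent palladium formed from Pd(dppf)Cl2 inserts into the C8–I bond with retention, the base-activated borate transfers its primary alkyl group to palladium, and reductive elimination forms the C8–C9 sp2–sp3 bond. The closest known reaction type is the macrocyclising B-alkyl Suzuki–Miyaura coupling of an in situ 9-BBN borane with a Z-alkenyl iodide. The 14-membered carbocycle is closed end to end at an unhindered primary carbon remote from the epoxide and the lactone, and slow addition at high dilution should favour ring closure over intermolecular coupling. No stereocentre is formed, and the Z geometry set in step 15 is carried through because oxidative addition and reductive elimination are stereoretentive. The selectivity needed (hydroboration of the vinyl group only, and no β-hydride elimination from the primary alkylpalladium) is secured by the steric demand of 9-BBN and by the wide-bite-angle dppf ligand with AsPh3.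

Step 17
Reactants: 26 bis-TBS macrocyclic lactone without the exocyclic methylene
Product: 28 C15-(dimethylaminomethyl) bis-TBS macrocyclic lactone (epimers at C15), via lithium lactone enolate 27 (not isolated)
Conditions: LiN(iPr)2, THF, −78 °C; CH2=NMe2+ I−, −78 °C to rt
Reagents that add atoms: N,N-dimethylmethyleneiminium iodide (Eschenmoser salt) C=[N+](C)C.[I-]
Why: Kinetic deprotonation at the only α-carbon of the lactone (C15) and Mannich alkylation of the lithium enolate with the iminium salt install the aminomethyl group, whose configuration does not matter.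

Step 18
Reactants: 28 C15-(dimethylaminomethyl) bis-TBS macrocyclic lactone
Product: 30 bis-TBS ether of the target (α-methylene lactone), via trimethylammonium iodide 29 (not isolated)
Conditions: MeI, CH2Cl2–MeOH, rt; then aq NaHCO3, rt
Reagents that add atoms: none
Why: Quaternisation and mild-base elimination of the β-ammonium lactone (second half of the Eschenmoser methylenation) give the exocyclic C15=C17 alkene.

Step 19
Reactants: 30 bis-TBS ether of the target
Product: 31 CNP0250657.1 (1S,3R,4S,6R,7Z,11R,12R)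
Conditions: Bu4NF, AcOH, THF, rt to 40 °C
Reagents that add atoms: none
Why: Buffered fluoride desilylation should cleave both silyl ethers without opening the epoxide or adding to the α-methylene lactone, so the six stereocentres and the Z alkene reach the target unchanged.

**Compound list**

1 | 6-methylcyclohex-2-en-1-one (racemic) | CC1CCC=CC1=O | starting material
2 | (E)-prop-1-enylboronic acid | C/C=C/B(O)O | starting material
3 | (5R)-2-methyl-5-[(E)-prop-1-enyl]cyclohexan-1-one (epimers at C2) | CC1CC[C@@H](/C=C/C)CC1=O | intermediate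
4 | trimethyl{[(5R)-2-methyl-5-[(E)-prop-1-enyl]cyclohex-1-en-1-yl]oxy}silane | C[Si](C)(C)OC1=C(C)CC[C@@H](/C=C/C)C1 | intermediate
5 | acrolein | C=CC=O | starting material
6 | lithium enolate (lithium (5R)-2-methyl-5-[(E)-prop-1-enyl]cyclohex-1-en-1-olate) | [Li]OC1=C(C)CC[C@@H](/C=C/C)C1 | intermediate
7 | dicyclohexylboron enolate of 3 | C1CCCCC1B(OC1=C(C)CC[C@@H](/C=C/C)C1)C1CCCCC1 | intermediate
8 | (2R,5R)-2-[(1R)-1-hydroxyprop-2-enyl]-2-methyl-5-[(E)-prop-1-enyl]cyclohexan-1-one | C1C(=O)[C@](C)(CC[C@H]1/C=C/C)[C@H](O)C=C | intermediate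
9 | (2R,5R)-2-methyl-5-[(E)-prop-1-enyl]-2-[(1R)-1-(TBS-oxy)prop-2-enyl]cyclohexan-1-one | C1C(=O)[C@](C)(CC[C@H]1/C=C/C)[C@H](O[Si](C)(C)C(C)(C)C)C=C | intermediate
10 | keto aldehyde, (1R,4R)-4-methyl-3-oxo-4-[(1R)-1-(TBS-oxy)prop-2-enyl]cyclohexane-1-carbaldehyde | C1C(=O)[C@](C)(CC[C@H]1C=O)[C@H](O[Si](C)(C)C(C)(C)C)C=C | intermediate
11 | (2R,5R)-5-(hydroxymethyl)-2-methyl-2-[(1R)-1-(TBS-oxy)prop-2-enyl]cyclohexan-1-one | C1C(=O)[C@](C)(CC[C@H]1CO)[C@H](O[Si](C)(C)C(C)(C)C)C=C | intermediate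
12 | (2R,5R)-5-(bromomethyl)-2-methyl-2-[(1R)-1-(TBS-oxy)prop-2-enyl]cyclohexan-1-one | C1C(=O)[C@](C)(CC[C@H]1CBr)[C@H](O[Si](C)(C)C(C)(C)C)C=C | intermediate
13 | (4R,7R)-4-(bromomethyl)-7-methyl-7-[(1R)-1-(TBS-oxy)prop-2-enyl]oxepan-2-one | C1C(=O)O[C@](C)(CC[C@H]1CBr)[C@H](O[Si](C)(C)C(C)(C)C)C=C | intermediate
14 | (R)-2-[(4-methoxybenzyloxy)methyl]oxirane | C1O[C@H]1COCc1ccc(OC)cc1 | starting material
15 | (2R)-1-(4-methoxybenzyloxy)pent-4-yn-2-ol | C#CC[C@@H](O)COCc1ccc(OC)cc1 | intermediate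
16 | Z-alkenylalane (O,C-bis(dimethylaluminium) derivative of 17 before iodination) | C[Al](C)/C=C(/C)C[C@@H](O[Al](C)C)COCc1ccc(OC)cc1 | intermediate
17 | (2R,4Z)-5-iodo-1-(4-methoxybenzyloxy)-4-methylpent-4-en-2-ol | I/C=C(/C)C[C@@H](O)COCc1ccc(OC)cc1 | intermediate
18 | alkylzinc bromide from 13 | C1C(=O)O[C@](C)(CC[C@H]1C[Zn]Br)[C@H](O[Si](C)(C)C(C)(C)C)C=C | intermediate
19 | (4S,7R)-4-[(2Z,5R)-5-hydroxy-6-(PMB-oxy)-3-methylhex-2-enyl]-7-methyl-7-[(1R)-1-(TBS-oxy)prop-2-enyl]oxepan-2-one | C1C(=O)O[C@](C)(CC[C@H]1C/C=C(/C)C[C@@H](O)COCc1ccc(OC)cc1)[C@H](O[Si](C)(C)C(C)(C)C)C=C | intermediate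
20 | (4S,7R)-4-{[(2R,3S)-3-[(2R)-2-hydroxy-3-(PMB-oxy)propyl]-3-methyloxiran-2-yl]methyl}-7-methyl-7-[(1R)-1-(TBS-oxy)prop-2-enyl]oxepan-2-one | C1C(=O)O[C@](C)(CC[C@H]1C[C@H]1O[C@@]1(C)C[C@@H](O)COCc1ccc(OC)cc1)[C@H](O[Si](C)(C)C(C)(C)C)C=C | intermediate
21 | (4S,7R)-4-{[(2R,3S)-3-[(2R)-3-(PMB-oxy)-2-(TBS-oxy)propyl]-3-methyloxiran-2-yl]methyl}-7-methyl-7-[(1R)-1-(TBS-oxy)prop-2-enyl]oxepan-2-one | C1C(=O)O[C@](C)(CC[C@H]1C[C@H]1O[C@@]1(C)C[C@@H](O[Si](C)(C)C(C)(C)C)COCc1ccc(OC)cc1)[C@H](O[Si](C)(C)C(C)(C)C)C=C | intermediate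
22 | (4S,7R)-4-{[(2R,3S)-3-[(2R)-3-hydroxy-2-(TBS-oxy)propyl]-3-methyloxiran-2-yl]methyl}-7-methyl-7-[(1R)-1-(TBS-oxy)prop-2-enyl]oxepan-2-one | C1C(=O)O[C@](C)(CC[C@H]1C[C@H]1O[C@@]1(C)C[C@@H](O[Si](C)(C)C(C)(C)C)CO)[C@H](O[Si](C)(C)C(C)(C)C)C=C | intermediate
23 | (4S,7R)-4-{[(2R,3S)-3-methyl-3-[(2R)-3-oxo-2-(TBS-oxy)propyl]oxiran-2-yl]methyl}-7-methyl-7-[(1R)-1-(TBS-oxy)prop-2-enyl]oxepan-2-one | C1C(=O)O[C@](C)(CC[C@H]1C[C@H]1O[C@@]1(C)C[C@@H](O[Si](C)(C)C(C)(C)C)C=O)[C@H](O[Si](C)(C)C(C)(C)C)C=C | intermediate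
24 | seco lactone with C8 Z-iodoalkene and C11 vinyl carbinol, (4S,7R)-4-{[(2R,3S)-3-[(2R,3Z)-4-iodo-2-(TBS-oxy)pent-3-enyl]-3-methyloxiran-2-yl]methyl}-7-methyl-7-[(1R)-1-(TBS-oxy)prop-2-enyl]oxepan-2-one | C1C(=O)O[C@](C)(CC[C@H]1C[C@H]1O[C@@]1(C)C[C@@H](O[Si](C)(C)C(C)(C)C)/C=C(/C)I)[C@H](O[Si](C)(C)C(C)(C)C)C=C | intermediate
25 | B-alkyl-9-BBN borane (boron on C9 of 24) | C1C(=O)O[C@](C)(CC[C@H]1C[C@H]1O[C@@]1(C)C[C@@H](O[Si](C)(C)C(C)(C)C)/C=C(/C)I)[C@H](O[Si](C)(C)C(C)(C)C)CCB1C2CCCC1CCC2 | intermediate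
26 | bis-TBS macrocyclic lactone without the exocyclic methylene (1S,3R,4S,6R,7Z,11R,12R) | C1C(=O)O[C@]2(C)CC[C@H]1C[C@H]1O[C@@]1(C)C[C@@H](O[Si](C)(C)C(C)(C)C)/C=C(/C)CC[C@H]2O[Si](C)(C)C(C)(C)C | intermediate
27 | lithium lactone enolate of 26 | C1=C(O[Li])O[C@]2(C)CC[C@H]1C[C@H]1O[C@@]1(C)C[C@@H](O[Si](C)(C)C(C)(C)C)/C=C(/C)CC[C@H]2O[Si](C)(C)C(C)(C)C | intermediate
28 | C15-(dimethylaminomethyl) bis-TBS macrocyclic lactone (epimers at C15) | CN(C)CC1C(=O)O[C@]2(C)CC[C@H]1C[C@H]1O[C@@]1(C)C[C@@H](O[Si](C)(C)C(C)(C)C)/C=C(/C)CC[C@H]2O[Si](C)(C)C(C)(C)C | intermediate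
29 | trimethylammonium iodide of 28 | C[N+](C)(C)CC1C(=O)O[C@]2(C)CC[C@H]1C[C@H]1O[C@@]1(C)C[C@@H](O[Si](C)(C)C(C)(C)C)/C=C(/C)CC[C@H]2O[Si](C)(C)C(C)(C)C.[I-] | intermediate
30 | bis-TBS ether of the target (α-methylene lactone) | C=C1C(=O)O[C@]2(C)CC[C@H]1C[C@H]1O[C@@]1(C)C[C@@H](O[Si](C)(C)C(C)(C)C)/C=C(/C)CC[C@H]2O[Si](C)(C)C(C)(C)C | intermediate
31 | CNP0250657.1 (1S,3R,4S,6R,7Z,11R,12R) | C=C1C(=O)O[C@]2(C)CC[C@H]1C[C@H]1O[C@@]1(C)C[C@@H](O)/C=C(/C)CC[C@H]2O | target

**Step count and risks**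

Total step count: 19. Longest linear sequence: 17 steps (steps 1–7, then 10–19, from 1); the side-chain fragment takes 2 steps (8, 9) before the union in step 10.

Steps most likely to fail:

1. Step 16. The intramolecular coupling may lose to intermolecular coupling (oligomers); the alkylborane may protodeboronate, or the alkylpalladium may undergo β-hydride elimination before ring closure; the aqueous carbonate may open the lactone. The fallback sets out from 24 and returns at 26, closing the same bond without a borate or aqueous base. 24 is hydroborated to 25 as before, but 25 is oxidised (NaBO3, THF–H2O) to the primary alcohol F1. I2, PPh3 and imidazole turn it into the primary iodide F2. Zn dust in THF–DMA inserts into the alkyl C–I bond only, giving the alkylzinc iodide F3, and Pd(PPh3)4 under high dilution closes C8–C9 by an intramolecular Negishi coupling to 26.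

2. Step 3. The two chair transition states may not be well differentiated, and the hindered aldolate may partly revert by retro-aldol, so the C11 carbinol configuration may not be fixed. The fallback sets out from 4 and returns at 8, replacing substrate control at C11 by reagent control. A Mukaiyama aldol of 4 with acrolein (TiCl4, CH2Cl2, −78 °C) gives the C11-epimeric aldols F4. Dess–Martin oxidation gives the ene-dione F5. Corey–Bakshi–Shibata reduction of the more reactive vinyl ketone (the oxazaborolidine enantiomer that treats the quaternary carbon as the large group, catecholborane, −78 °C) gives 8.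

3. Step 15. The basic ylide may enolise or epimerise the α-silyloxy aldehyde, the ylide may lose iodine, and the Z selectivity may erode. The fallback sets out from 23 and returns at 26. CBr4 and PPh3 with 2,6-lutidine convert 23 into the 1,1-dibromoalkene F6. Coupling with MeZnCl under PdCl2(DPEphos) catalysis replaces only the bromine trans to C6 and gives the Z-bromoalkene F7. F7 is hydroborated with 9-BBN to the B-alkyl borane F8 and cyclised under the conditions of step 16 to 26.

**Further compounds**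

F1 | step 16 | primary alcohol (C9–OH) from 24 | C1C(=O)O[C@](C)(CC[C@H]1C[C@H]1O[C@@]1(C)C[C@@H](O[Si](C)(C)C(C)(C)C)/C=C(/C)I)[C@H](O[Si](C)(C)C(C)(C)C)CCO
F2 | step 16 | primary iodide (C9–I) | C1C(=O)O[C@](C)(CC[C@H]1C[C@H]1O[C@@]1(C)C[C@@H](O[Si](C)(C)C(C)(C)C)/C=C(/C)I)[C@H](O[Si](C)(C)C(C)(C)C)CCI
F3 | step 16 | alkylzinc iodide (zinc on C9) | C1C(=O)O[C@](C)(CC[C@H]1C[C@H]1O[C@@]1(C)C[C@@H](O[Si](C)(C)C(C)(C)C)/C=C(/C)I)[C@H](O[Si](C)(C)C(C)(C)C)CC[Zn]I
F4 | step 3 | C11-epimeric aldols, (2R,5R)-2-(1-hydroxyprop-2-enyl)-2-methyl-5-[(E)-prop-1-enyl]cyclohexan-1-one | C1C(=O)[C@](C)(CC[C@H]1/C=C/C)C(O)C=C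
F5 | step 3 | ene-dione, (2S,5R)-2-acryloyl-2-methyl-5-[(E)-prop-1-enyl]cyclohexan-1-one | C1C(=O)[C@](C)(CC[C@H]1/C=C/C)C(=O)C=C
F6 | step 15 | 1,1-dibromoalkene from 23 | C1C(=O)O[C@](C)(CC[C@H]1C[C@H]1O[C@@]1(C)C[C@@H](O[Si](C)(C)C(C)(C)C)C=C(Br)Br)[C@H](O[Si](C)(C)C(C)(C)C)C=C
F7 | step 15 | Z-bromoalkene analogue of 24 | C1C(=O)O[C@](C)(CC[C@H]1C[C@H]1O[C@@]1(C)C[C@@H](O[Si](C)(C)C(C)(C)C)/C=C(/C)Br)[C@H](O[Si](C)(C)C(C)(C)C)C=C
F8 | step 15 | B-alkyl-9-BBN borane from F7 | C1C(=O)O[C@](C)(CC[C@H]1C[C@H]1O[C@@]1(C)C[C@@H](O[Si](C)(C)C(C)(C)C)/C=C(/C)Br)[C@H](O[Si](C)(C)C(C)(C)C)CCB1C2CCCC1CCC2
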